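the same everywhere: starting complex 0.50 mM

| run | incoming ligand | remark | time |
|---|---|---|---|
| spring | 2.1 equiv | run made earlier |  |
| winter | 3.3 equiv | run made earlier |  |
| flask | 1.50 equiv |  | 3.0 h |

| run | time / h | complex with two exchanged / % | side product / % | complex with three exchanged / % |
|---|---|---|---|---|
| spring | 0.333 | 56.0 | 4.0 | 32.3 |
| spring | 0.667 | 55.6 | 5.3 | 31.1 |
| spring | 1.00 | 56.0 | 5.6 | 31.3 |
| spring | 1.33 | 55.0 | 4.3 | 32.3 |
| spring | 1.50 | 55.8 | 4.5 | 31.9 |
| spring | 2.00 | 56.5 | 4.9 | 32.3 |
| spring | 2.50 | 55.3 | 5.7 | 31.9 |
| winter | 0.333 | 0.6 | 0.5 | 98.6 |
| winter | 0.667 | 0 | 1.8 | 99.2 |
| winter | 1.00 | 0.6 | 1.4 | 98.4 |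
| winter | 1.33 | 0 | 1.4 | 98.7 |
| winter | 1.50 | 0 | 2.2 | 98.2 |
| winter | 2.00 | 0 | 0.8 | 99.2 |
| winter | 2.50 | 0 | 1.0 | 99.6 |

(each reading ± 0.5 percentage points)

- the reaction counts as stopped when no species that holds the starting complex changes by six tenths of a point or more over the second half of the time

* which holds at 3.0 h: what has brought the reaction to rest, or that it has not come to rest (all of the starting complex has reacted / it is still moving / the incoming ligand has run out first)
* how much complex with two exchanged there is at 3.0 h, in percent of the starting complex charged
* how much side product there is at 3.0 h, in percent of the starting complex charged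
* how much complex with three exchanged there is at 3.0 h, in percent of the starting complex charged

I cannot get a rate out of these runs: spring and winter stand flat, within the scatter, from the first reading at 0.333 h, so I have to work from the charge instead of the clock. At the last spring reading the two complexes, with two and three incoming ligands each, hold 2.06 equivalents against the 2.1 equiv charged, so I take the incoming ligand as the limiting reagent there and, with 1.50 equiv, in this flask too.

My reckoning goes to the side product, which reads 4.90% of the charge on average in spring and 1.30% in winter, more at the lower charge. I go to logarithms and draw a straight line through these two averages: on that line, with the starting complex at 0.50 mM, the side product falls by a power of ten for every 2.08 equiv of incoming ligand added, and this stretch of charge I call the decade width. This flask lies 0.600 equiv below spring, which is 0.288 of a decade, so I expect 9.51% side product.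

The forecast differs from me on that number: it says the incoming ligand has run out first, with 55% complex with two exchanged, 5% side product and 12.5% complex with three exchanged, on the ground that “Starting complex therefore survives only because ligand ran out”.

The flask gives this: the incoming ligand has run out first, with 54.5% complex with two exchanged, 11.0% side product and 9.99% complex with three exchanged.

    starting complex → decomposition product (k = 1.70 × 10⁻⁵ s⁻¹)
    complex with one exchanged → side product (k = 0.0180 s⁻¹)
    starting complex ⇌ dormant form (K = 3.00, k = 0.0120 s⁻¹)
    complex with one exchanged + incoming ligand → leaving ligand + complex with two exchanged (k = 1400 M⁻¹ s⁻¹)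
    starting complex + incoming ligand → leaving ligand + complex with one exchanged (k = 430 M⁻¹ s⁻¹)
    complex with two exchanged + incoming ligand → leaving ligand + complex with three exchanged (k = 89.0 M⁻¹ s⁻¹)

The side product in this flask stands 1.5 percentage points above my 9.51%. Changing the amount of incoming ligand from spring to this flask takes it from 4.82% to 11.0%, while changing the time leaves it at 4.82%. The decade width of 2.08 equiv places a flask with 2.50 equiv of incoming ligand 0.192 of a decade above spring, which reckons 3.15% side product; that flask holds 2.81%.

All runs were computed on assumed constants.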